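What is left of the solid electrophile after 60.0 min hardly depends on the charge: 45.6% in the grey run with 0.64 equiv of nucleophile, 45.9% in the ochre run with 1.4 equiv. The readings fall on a nearly straight line. Call the solid gone into solution by the asked time, on that line, the supply S: 81.6% of the charge.

in all of them: solid electrophile 0.40 M

| run | nucleophile | remark | time |
|---|---|---|---|
| grey | 0.64 equiv | run made earlier |  |
| ochre | 1.4 equiv | run made earlier |  |
| oak | 0.800 equiv |  | 1.5 h |
| larch | 1.20 equiv |  | 1.5 h |
| cedar | 1.80 equiv |  | 1.5 h |

| run | time / min | solid electrophile / % | target / % |
|---|---|---|---|
| grey | 8.00 | 90.0 | 2.1 |
| grey | 20.0 | 79.7 | 3.0 |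
| grey | 40.0 | 64.2 | 11.7 |
| grey | 60.0 | 45.6 | 17.1 |
| ochre | 15.0 | 86.0 | 5.6 |
| ochre | 30.0 | 70.7 | 14.3 |
| ochre | 50.0 | 52.9 | 29.3 |
| ochre | 60.0 | 45.9 | 32.2 |

(scatter of a reading: 1 percentage point)

* part of the solid electrophile that has reacted (what has only dissolved counts as not reacted) at the end, oak
* part of the solid electrophile that has reacted (what has only dissolved counts as not reacted) at the end, larch
* part of the solid electrophile that has reacted (what has only dissolved counts as not reacted) at the end, cedar
* what raising the equivalents of nucleophile from its lowest to its highest value here does to the part of the solid electrophile that has reacted (what has only dissolved counts as not reacted) (changes below 5 percentage points count as none) (no change / it falls / it rises)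

- in percentages every species weighs as the solid electrophile in it: one self-condensation product counts as two
- as a solid, counted per litre of solution: solid electrophile
- reactions considered so far: electrophile + nucleophile -> acid set free + target; nucleophile + acid set free <-> protonated nucleophile; acid set free + target -> side product; 2 electrophile -> self-condensation product; solid electrophile <-> electrophile
- at the start none of the solid electrophile is in solution
- what has only dissolved of solid electrophile counts as not reacted

Target lags behind the solid lost. The gap at the last reading is 37.3% in grey and 21.9% in ochre. Two people read this gap differently.

The forecaster holds that the gap waits in solution for nucleophile: “dissolved electrophile accumulates”. Reacted then means mainly coupled. The forecast is 33% for oak, 45% for larch and 57% for cedar, and it rises.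

I hold that dissolved electrophile can also react with itself, and that counts as reacted. My first round says nothing stands in solution, so every flask gives S and the trend is flat. But the gaps are there, so something may stand. Going round again, I subtract each gap from S, using the run nearest in charge. Oak gets 44.3% and cedar 59.7% as low estimates, S is the high one, and the trend rises. My low cedar estimate lies above the forecast's cedar value.

The flasks give 58.8% for oak, 63.5% for larch and 69.9% for cedar. With more nucleophile it rises, by 11 percentage points. Each lies above the forecast's range and below S.

    electrophile + nucleophile → acid set free + target (k = 0.140 L mol⁻¹ min⁻¹)
    nucleophile + acid set free ⇌ protonated nucleophile, settled at all times (K = 3700 L mol⁻¹)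
    acid set free + target → side product (k = 0.500 L mol⁻¹ min⁻¹)
    2 electrophile → self-condensation product (k = 0.190 L mol⁻¹ min⁻¹)
    solid electrophile ⇌ electrophile, rate k5*(cs5 - [electrophile]) while solid is left; crystals form when [electrophile] > cs5 (solubility = 0.270 M, k = 0.0160 min⁻¹)

S minus the electrophile dissolved at the end gives 63.1% for oak and 68.2% for cedar, close to the results. In oak S serves as a yardstick since going into solution is the rate-limiting step. The forecast's view has its region: oak run without self-condensation gives 34.7%, near the forecast's 33%. That step is part of the difference.

Now take cedar's recipe stopped at 50 min. S scaled to that time is 45.3%, and minus the 10.5% dissolved it gives 34.9%. The computed result is 37.2%.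

Readings and results are calculated from invented constants; noise was put on by code.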